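**Plan**
- **Cuts, in retrosynthetic order:** O–Si; C2'–C3' of the diene (Suzuki–Miyaura coupling of an (E)-alkenylboronate with a (Z)-alkenyl iodide); the terminal CH2 of a vinyl group on C2 (cross metathesis); C2–C3 of the dihydropyran ring; O1–C2 (phenol plus ethyl but-2-ynoate); C3=C4 (Wittig).
- **Enabling feature:** C2 bears O1 and is allylic to C1'=C2'. Allylic transposition therefore makes C2 the γ-carbon of an achiral (E)-γ-aryloxyallyl phosphate, and the O1 lone pair directs attack to C2. The C3–C4 bridge on the benzene ring is the anti-Markovnikov hydroboration adduct of an o-vinyl group, so C3 is a latent unstabilised nucleophile and no activating group has to be removed.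
- **Forward order:** the benzene ring is bought, the O1–C2 tether is made, and the pyran ring is closed at the fully substituted C2 (step 6). The vinyl group becomes the (E)-alkenylboronate, which is joined to the C14 (Z)-iodide carrying the bought cyclohexene ring. Desilylation ends the route.
- **Stereochemistry:** C2 (R) comes from a chiral bisphosphine–copper catalyst that selects one enantiotopic alkene face. 1'E comes from cross metathesis and 3'Z from syn-carbocupration of propyne. Both geometries pass through a stereoretentive coupling.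

Key step: step 6

Remark: C2 of the target is R (O1 > C1' > C3 > CH3). The sense of induction of the copper catalyst on this substrate class cannot be derived from precedent, so the enantiomer of DTBM-SEGPHOS (both are equally available) is chosen once a first run (chiral HPLC of 9) shows the sense.

**Step 1**
Reactants: 1 2,5-dihydroxybenzaldehyde
Product: 2 2-hydroxy-5-(triisopropylsilyloxy)benzaldehyde
Conditions: TIPSCl (1.05 equiv), imidazole, CH2Cl2, 0 °C
Reagents that add atoms: triisopropylsilyl chloride, CC(C)[Si](Cl)(C(C)C)C(C)C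
Why: Selective O-silylation, since the 2-OH is hydrogen-bonded to and flanked by the aldehyde, so the bulky silyl chloride should take the free 5-OH.

**Step 2**
Reactants: 2 2-hydroxy-5-(triisopropylsilyloxy)benzaldehyde
Product: 3 2-ethenyl-4-(triisopropylsilyloxy)phenol
Conditions: Ph3PCH3Br (2.3 equiv), KOtBu (2.2 equiv), THF, 0 to 23 °C
Reagents that add atoms: methyltriphenylphosphonium bromide, C[P+](c1ccccc1)(c1ccccc1)c1ccccc1.[Br-]
Why: Wittig methylenation of a salicylaldehyde with excess ylide (one equivalent is consumed by the phenol) is a standard entry to o-vinylphenols, and the aryl TIPS ether tolerates the base.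

**Step 3**
Reactants: 3 2-ethenyl-4-(triisopropylsilyloxy)phenol; 4 ethyl but-2-ynoate
Product: 5 ethyl (2E)-3-[2-ethenyl-4-(triisopropylsilyloxy)phenoxy]but-2-enoate
Conditions: Cs2CO3 (20 mol %), BHT (trace), MeCN, 40 °C
Reagents that add atoms: none
Why: Base-catalysed oxa-Michael addition of a phenoxide to an alkynoate, in which reversible phenoxide addition should let the more stable E isomer (aryloxy trans to the ester) accumulate, any Z isomer being removed by chromatography.

**Step 4**
Reactants: 5 ethyl (2E)-3-[2-ethenyl-4-(triisopropylsilyloxy)phenoxy]but-2-enoate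
Product: 6 (2E)-3-[2-ethenyl-4-(triisopropylsilyloxy)phenoxy]but-2-en-1-ol
Conditions: DIBAL-H (2.2 equiv), CH2Cl2, −78 °C; Rochelle salt
Reagents that add atoms: none
Why: 1,2-Reduction of a β-aryloxy enoate with DIBAL-H at low temperature should give the allylic alcohol with the alkene geometry unchanged, and a non-acidic work-up protects the enol ether.

**Step 5**
Reactants: 6 (2E)-3-[2-ethenyl-4-(triisopropylsilyloxy)phenoxy]but-2-en-1-ol
Product: 7 diethyl (2E)-3-[2-ethenyl-4-(triisopropylsilyloxy)phenoxy]but-2-en-1-yl phosphate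
Conditions: ClP(O)(OEt)2, pyridine, DMAP (cat.), CH2Cl2, 0 °C; cold NaHCO3 wash, no chromatography
Reagents that add atoms: diethyl chlorophosphate, CCOP(=O)(Cl)OCC
Why: O-Phosphorylation of a primary allylic alcohol is routine, and because the aryloxy donor makes this phosphate more ionisable than a prenyl phosphate, it is kept cold and base-washed and is used at once.

**Step 6**
Reactants: 7 diethyl (2E)-3-[2-ethenyl-4-(triisopropylsilyloxy)phenoxy]but-2-en-1-yl phosphate
Product: 9 (2R)-2-ethenyl-2-methyl-6-(triisopropylsilyloxy)-3,4-dihydro-2H-chromene, via B-alkyl-9-BBN adduct 8 (not isolated)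
Conditions: (9-BBN-H)2 (0.5 equiv), THF, 23 °C; then KOtBu (1.0 equiv), CuOTf·0.5 toluene (10 mol %), DTBM-SEGPHOS (12 mol %, whichever enantiomer leads to the 2R product), THF (0.02 M), 0 to 23 °C
Reagents that add atoms: none
Why: Proposed new method: 9-BBN-H should add only to the terminal styrene C3=C4 with boron on C3 (the trisubstituted, phosphate-deactivated enol-ether alkene is far slower), alkoxide-assisted B-to-Cu transmetalation then places copper on C3, and this alkylcopper(I) attacks the tethered allylic phosphate in SN2' fashion (π-complexation of C2=C1', oxidative addition anti to the phosphate with copper on C2, reductive elimination C3–C2), which releases C1'=C2' as a vinyl group. The closest known reaction type is the copper-catalysed γ-selective allyl–alkyl coupling of alkyl-9-BBN reagents with allylic phosphates or chlorides, whose bisphosphine-ligated enantioselective form builds all-carbon quaternary centres from γ,γ-disubstituted substrates, and the copper-catalysed SN2' alkylation of γ-acyloxyallyl bromides shows that an oxygen-bearing γ-carbon accepts the alkyl group, so the new elements are the intramolecular setting and the γ-aryloxy substituent. The dihydropyran ring closes in the 6-exo-trig mode, the attacked double bond lying outside the new ring. The only stereocentre, C2, is controlled by the C2-symmetric bisphosphine on copper, which selects one enantiotopic face of the geometrically pure (E)-alkene, while the freely rotating CH2OP(O)(OEt)2 group can stand anti on either face. γ- over α-attack is secured by ring size (six against eight with an E-alkene inside) and by the O1 lone pair that stabilises positive charge at C2, and cyclisation over oligomerisation is secured by high dilution. Boron and phosphate leave in the same operation, so nothing has to be removed afterwards.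

**Step 7**
Reactants: 9 (2R)-2-ethenyl-2-methyl-6-(triisopropylsilyloxy)-3,4-dihydro-2H-chromene; 10 vinylboronic acid pinacol ester
Product: 11 (2R)-2-methyl-2-[(E)-2-(4,4,5,5-tetramethyl-1,3,2-dioxaborolan-2-yl)ethenyl]-6-(triisopropylsilyloxy)-3,4-dihydro-2H-chromene
Conditions: 10 (3 equiv), Hoveyda–Grubbs II (5 mol %), CH2Cl2, 40 °C
Reagents that add atoms: none
Why: Olefin cross metathesis between a vinyl group on a fully substituted allylic carbon, which does not homodimerise and has no allylic hydrogen to isomerise, and excess vinylboronate should give the E-alkenylboronate, because C2 and Bpin avoid each other in the metallacyclobutane.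

**Step 8**
Reactants: 12 2-(2,6,6-trimethylcyclohex-1-en-1-yl)acetaldehyde (β-homocyclocitral)
Product: 13 2-(2,6,6-trimethylcyclohex-1-en-1-yl)ethan-1-ol
Conditions: NaBH4, MeOH, 0 °C
Reagents that add atoms: none
Why: Borohydride reduction of the aldehyde is fast at 0 °C and leaves the tetrasubstituted β,γ-double bond in place.

**Step 9**
Reactants: 13 2-(2,6,6-trimethylcyclohex-1-en-1-yl)ethan-1-ol
Product: 14 2-(2-bromoethyl)-1,3,3-trimethylcyclohex-1-ene
Conditions: CBr4, PPh3, CH2Cl2, 0 °C
Reagents that add atoms: carbon tetrabromide, BrC(Br)(Br)Br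
Why: The Appel reaction converts a primary alcohol into the bromide under neutral conditions that do not touch the hindered alkene.

**Step 10**
Reactants: 14 2-(2-bromoethyl)-1,3,3-trimethylcyclohex-1-ene; 15 propyne
Product: 19 2-[(3Z)-4-iodo-3-methylbut-3-en-1-yl]-1,3,3-trimethylcyclohex-1-ene, via Grignard reagent 16 (not isolated), via alkylcopper 17 (not isolated), via (Z)-alkenylcopper 18 (not isolated)
Conditions: Mg, Et2O, 35 °C; CuBr·SMe2, Et2O/Me2S, −45 °C; 15, −25 °C; I2, THF, −78 to 0 °C
Reagents that add atoms: iodine, II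
Why: syn-Carbocupration of a terminal alkyne puts the alkyl group on the internal carbon and copper on the terminus of the same face, and iodinolysis of C–Cu goes with retention, which fixes the chain cis to iodine (Z).

**Step 11**
Reactants: 11 (2R)-2-methyl-2-[(E)-2-(4,4,5,5-tetramethyl-1,3,2-dioxaborolan-2-yl)ethenyl]-6-(triisopropylsilyloxy)-3,4-dihydro-2H-chromene; 19 2-[(3Z)-4-iodo-3-methylbut-3-en-1-yl]-1,3,3-trimethylcyclohex-1-ene
Product: 20 (2R)-2-methyl-2-[(1E,3Z)-4-methyl-6-(2,6,6-trimethylcyclohex-1-en-1-yl)hexa-1,3-dien-1-yl]-6-(triisopropylsilyloxy)-3,4-dihydro-2H-chromene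
Conditions: Pd(PPh3)4 (5 mol %), K3PO4 (aq), THF, 23 °C, degassed, dark
Reagents that add atoms: none
Why: Suzuki–Miyaura coupling of an alkenylboronate with an alkenyl iodide proceeds with retention at both sp2 carbons, and oxidative addition into C–I at room temperature should outrun ionisation of the allylic aryl ether.

**Step 12**
Reactants: 20 (2R)-2-methyl-2-[(1E,3Z)-4-methyl-6-(2,6,6-trimethylcyclohex-1-en-1-yl)hexa-1,3-dien-1-yl]-6-(triisopropylsilyloxy)-3,4-dihydro-2H-chromene
Product: 21 (2R)-2-methyl-2-[(1E,3Z)-4-methyl-6-(2,6,6-trimethylcyclohex-1-en-1-yl)hexa-1,3-dien-1-yl]-3,4-dihydro-2H-chromen-6-ol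
Conditions: TBAF/AcOH (1:1), THF, 0 °C
Reagents that add atoms: none
Why: Fluoride cleaves the aryl silyl ether, and the acetic acid buffer keeps the medium near neutral, so the acid-labile tertiary dienylic aryl ether and the oxidation-prone phenolate are both spared.

**Compound list**
1 | 2,5-dihydroxybenzaldehyde | O=Cc1cc(O)ccc1O | starting material
2 | 2-hydroxy-5-(triisopropylsilyloxy)benzaldehyde | O=Cc1cc(O[Si](C(C)C)(C(C)C)C(C)C)ccc1O | intermediate
3 | 2-ethenyl-4-(triisopropylsilyloxy)phenol | C=Cc1cc(O[Si](C(C)C)(C(C)C)C(C)C)ccc1O | intermediate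
4 | ethyl but-2-ynoate | CC#CC(=O)OCC | starting material
5 | ethyl (2E)-3-[2-ethenyl-4-(triisopropylsilyloxy)phenoxy]but-2-enoate | CCOC(=O)/C=C(\C)Oc1ccc(O[Si](C(C)C)(C(C)C)C(C)C)cc1C=C | intermediate
6 | (2E)-3-[2-ethenyl-4-(triisopropylsilyloxy)phenoxy]but-2-en-1-ol | OC/C=C(\C)Oc1ccc(O[Si](C(C)C)(C(C)C)C(C)C)cc1C=C | intermediate
7 | diethyl (2E)-3-[2-ethenyl-4-(triisopropylsilyloxy)phenoxy]but-2-en-1-yl phosphate | CCOP(=O)(OCC)OC/C=C(\C)Oc1ccc(O[Si](C(C)C)(C(C)C)C(C)C)cc1C=C | intermediate
8 | diethyl (2E)-3-{2-[2-(9-borabicyclo[3.3.1]nonan-9-yl)ethyl]-4-(triisopropylsilyloxy)phenoxy}but-2-en-1-yl phosphate | CCOP(=O)(OCC)OC/C=C(\C)Oc1ccc(O[Si](C(C)C)(C(C)C)C(C)C)cc1CCB1C2CCCC1CCC2 | intermediate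
9 | (2R)-2-ethenyl-2-methyl-6-(triisopropylsilyloxy)-3,4-dihydro-2H-chromene | C=C[C@@]1(C)CCc2cc(O[Si](C(C)C)(C(C)C)C(C)C)ccc2O1 | intermediate
10 | vinylboronic acid pinacol ester | C=CB1OC(C)(C)C(C)(C)O1 | starting material
11 | (2R)-2-methyl-2-[(E)-2-(4,4,5,5-tetramethyl-1,3,2-dioxaborolan-2-yl)ethenyl]-6-(triisopropylsilyloxy)-3,4-dihydro-2H-chromene | CC1(C)OB(/C=C/[C@@]2(C)CCc3cc(O[Si](C(C)C)(C(C)C)C(C)C)ccc3O2)OC1(C)C | intermediate
12 | 2-(2,6,6-trimethylcyclohex-1-en-1-yl)acetaldehyde | CC1=C(CC=O)C(C)(C)CCC1 | starting material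
13 | 2-(2,6,6-trimethylcyclohex-1-en-1-yl)ethan-1-ol | CC1=C(CCO)C(C)(C)CCC1 | intermediate
14 | 2-(2-bromoethyl)-1,3,3-trimethylcyclohex-1-ene | CC1=C(CCBr)C(C)(C)CCC1 | intermediate
15 | propyne | CC#C | starting material
16 | 2-(2,6,6-trimethylcyclohex-1-en-1-yl)ethylmagnesium bromide | CC1=C(CC[Mg]Br)C(C)(C)CCC1 | intermediate
17 | 2-(2,6,6-trimethylcyclohex-1-en-1-yl)ethylcopper(I) | CC1=C(CC[Cu])C(C)(C)CCC1 | intermediate
18 | (1Z)-2-methyl-4-(2,6,6-trimethylcyclohex-1-en-1-yl)but-1-en-1-ylcopper(I) | CC1=C(CC/C(C)=C\[Cu])C(C)(C)CCC1 | intermediate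
19 | 2-[(3Z)-4-iodo-3-methylbut-3-en-1-yl]-1,3,3-trimethylcyclohex-1-ene | CC1=C(CC/C(C)=C\I)C(C)(C)CCC1 | intermediate
20 | (2R)-2-methyl-2-[(1E,3Z)-4-methyl-6-(2,6,6-trimethylcyclohex-1-en-1-yl)hexa-1,3-dien-1-yl]-6-(triisopropylsilyloxy)-3,4-dihydro-2H-chromene | CC1=C(CC/C(C)=C\C=C\[C@@]2(C)CCc3cc(O[Si](C(C)C)(C(C)C)C(C)C)ccc3O2)C(C)(C)CCC1 | intermediate
21 | (2R)-2-methyl-2-[(1E,3Z)-4-methyl-6-(2,6,6-trimethylcyclohex-1-en-1-yl)hexa-1,3-dien-1-yl]-3,4-dihydro-2H-chromen-6-ol | CC1=C(CC/C(C)=C\C=C\[C@@]2(C)CCc3cc(O)ccc3O2)C(C)(C)CCC1 | target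

**Step count**
Total step count: 12.
Longest linear sequence: 9 (steps 1–7, 11, 12). Steps 8–10 form the side branch.

**Steps most likely to fail**

**1. Step 6.** Four processes may spoil it:
- ionisation or 1,4-elimination of the γ-aryloxyallyl phosphate before copper engages;
- slow boron-to-copper transfer with protodeboronation;
- intermolecular coupling;
- poor facial selectivity at the enol-ether alkene.

The fallback uses known chemistry and closes the ring at O1–C2 instead. It sets out from 3 and returns at 9. Hydroboration of 3 with 9-BBN-H (2.2 equiv, the phenol consuming one) gives the O,C-bis(9-BBN) adduct F1. trans-Hydroalumination of but-2-yn-1-ol with Red-Al followed by iodine gives (Z)-3-iodobut-2-en-1-ol F2. B-alkyl Suzuki–Miyaura coupling of the two (PdCl2(dppf), aq K3PO4, THF) gives the (Z)-allylic alcohol phenol F3. One equivalent of methyl chloroformate with pyridine at low temperature gives the allylic methyl carbonate F4. Palladium-catalysed asymmetric allylic O-alkylation of the free phenol (Pd2(dba)3, the C2-symmetric DACH-phenyl bis(2-diphenylphosphinobenzamide) ligand in the suitable antipode, AcOH, CH2Cl2) then closes the pyran ring at the tertiary allyl terminus to 9.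

**2. Step 7.** Metathesis at the vinyl group next to the fully substituted C2 may be so slow that self-metathesis of the vinylboronate and catalyst decay win. The fallback sets out from 9 and returns at 11 by hydrometalation instead of metathesis. Lemieux–Johnson cleavage (OsO4 cat., NaIO4, 2,6-lutidine) gives the (2R)-chromane-2-carbaldehyde F5. Lithiated trimethylsilyldiazomethane (Colvin rearrangement, THF, −78 °C) gives the (2R)-2-ethynylchromane F6. syn-Hydroboration with pinacolborane (Cp2ZrHCl cat., Et3N cat.) then gives 11.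

**3. Step 11.** Pd(0) may ionise the tertiary allylic aryl ether C2–O1, with loss of configuration or ring opening. The trisubstituted Z-alkene may also drift to E if the hindered boronate couples slowly. The fallback is a palladium-free union that sets out from 11 and 19 and returns at 20. Iododeboronation of 11 with NaOH then I2 (retention) gives the (E)-alkenyl iodide F7. Iodine–lithium exchange on 19 (t-BuLi, Et2O, −78 °C) gives the (Z)-alkenyllithium F8, which is quenched with Bu3SnCl to the (Z)-alkenylstannane F9. Copper(I) thiophene-2-carboxylate in NMP at 0 to 23 °C then joins the iodide and the stannane to 20 with retention at both alkenes.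

**Further compounds**
F1 | step 6 | 9-{2-[2-(9-borabicyclo[3.3.1]nonan-9-yloxy)-5-(triisopropylsilyloxy)phenyl]ethyl}-9-borabicyclo[3.3.1]nonane | CC(C)[Si](Oc1ccc(OB2C3CCCC2CCC3)c(CCB2C3CCCC2CCC3)c1)(C(C)C)C(C)C
F2 | step 6 | (Z)-3-iodobut-2-en-1-ol | C/C(I)=C/CO
F3 | step 6 | 2-[(3Z)-5-hydroxy-3-methylpent-3-en-1-yl]-4-(triisopropylsilyloxy)phenol | C/C(CCc1cc(O[Si](C(C)C)(C(C)C)C(C)C)ccc1O)=C/CO
F4 | step 6 | (2Z)-5-[2-hydroxy-5-(triisopropylsilyloxy)phenyl]-3-methylpent-2-en-1-yl methyl carbonate | C/C(CCc1cc(O[Si](C(C)C)(C(C)C)C(C)C)ccc1O)=C/COC(=O)OC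
F5 | step 7 | (2R)-2-methyl-6-(triisopropylsilyloxy)-3,4-dihydro-2H-chromene-2-carbaldehyde | O=C[C@@]1(C)CCc2cc(O[Si](C(C)C)(C(C)C)C(C)C)ccc2O1
F6 | step 7 | (2R)-2-ethynyl-2-methyl-6-(triisopropylsilyloxy)-3,4-dihydro-2H-chromene | C#C[C@@]1(C)CCc2cc(O[Si](C(C)C)(C(C)C)C(C)C)ccc2O1
F7 | step 11 | (2R)-2-[(E)-2-iodoethenyl]-2-methyl-6-(triisopropylsilyloxy)-3,4-dihydro-2H-chromene | I/C=C/[C@@]1(C)CCc2cc(O[Si](C(C)C)(C(C)C)C(C)C)ccc2O1
F8 | step 11 | (1Z)-2-methyl-4-(2,6,6-trimethylcyclohex-1-en-1-yl)but-1-en-1-yllithium | CC1=C(CC/C(C)=C\[Li])C(C)(C)CCC1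
F9 | step 11 | tributyl[(1Z)-2-methyl-4-(2,6,6-trimethylcyclohex-1-en-1-yl)but-1-en-1-yl]stannane | CC1=C(CC/C(C)=C\[Sn](CCCC)(CCCC)CCCC)C(C)(C)CCC1
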